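Late in the two flasks elm and maple, the question is what fraction of the coupled material, target plus isomer of the product, is left as target. So I reckon with that fraction left, the selectivity for target, and not with the amount made.

| setting | autumn | dusk | spring | elm | maple |
|---|---|---|---|---|---|
| substrate | 0.14 M | 0.22 M | 0.10 M | 0.10 M | 0.10 M |
| coupling partner | 0.50 equiv | 0.50 equiv | 0.25 equiv | 0.500 equiv | 0.500 equiv |
| free catalyst | 0.056 mol% | 0.056 mol% | 0.056 mol% | 0.056 mol% | 0.056 mol% |
| temperature | 55 °C | 90 °C | 55 °C |  |  |
| remark | run made earlier | run made earlier | run made earlier | at 60 °C until 8.0 min, from then on at 120 °C | at 60 °C throughout |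
| time |  |  |  | 40 min | 150 min |

| run | time / min | target / % | isomer of the product / % |
|---|---|---|---|
| autumn | 1.50 | 2.9 | 0.4 |
| autumn | 5.00 | 4.2 | 0 |
| autumn | 8.00 | 4.1 | 0.1 |
| autumn | 12.0 | 6.8 | 1.1 |
| autumn | 20.0 | 10.9 | 0 |
| autumn | 25.0 | 14.2 | 1.9 |
| dusk | 0.417 | 1.9 | 0.2 |
| dusk | 0.667 | 4.1 | 2.2 |
| dusk | 1.00 | 5.6 | 2.1 |
| dusk | 2.00 | 9.1 | 4.7 |
| dusk | 3.00 | 8.2 | 8.2 |
| dusk | 6.00 | 15.0 | 21.7 |
| spring | 2.00 | 0.3 | 0 |
| spring | 6.00 | 2.3 | 0.7 |
| spring | 12.0 | 5.1 | 0 |
| spring | 15.0 | 5.4 | 0.7 |
| spring | 25.0 | 10.9 | 0.3 |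

(each reading ± 1 percentage point)

- the share counts what is present at the end, not what went on to other products

1. which one finishes higher in share of target in all that became target or isomer of the product ("neither" within 2 percentage points) (elm / maple / neither)
2. share of target in all that became target or isomer of the product, elm
3. share of target in all that became target or isomer of the product, maple

I read the tables column against column: isomer per target, divided by the time of the row. In dusk this gives 0.258 min⁻¹ at 2.00 min, 0.333 min⁻¹ at 3.00 min and 0.241 min⁻¹ at 6.00 min. In these readings the ratio grows roughly in step with time, and I keep the last row.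

At 55 °C a single row is lost in the scatter of 1 percentage point, so I add the last rows of autumn and spring, both at 25.0 min. That gives the ratio growth g, the isomer gained per target per minute, as 0.00351 min⁻¹. Taking g to depend on temperature and not on the charges, which differ between these runs, I get a temperature constant of 14400 K.

If the ratio goes on growing in step with time, the fraction left is one over one plus g times the time. For maple at 60 °C, I extrapolate g to 0.00678 min⁻¹, and over 150 min I reckon the fraction left at 49.6%. For elm at 120 °C, I extrapolate g to 4.97 min⁻¹. Counting the 32.0 min of the hot stretch, I reckon the fraction left at 0.624%.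

The forecast names maple, with 3% for elm (0% to 22%) and 33% for maple (18% to 52%), and reads “That points to sequential isomerisation, target → isomer.”; my number stands higher for maple and lower for elm.

The flasks give 12.6% for elm and 70.6% for maple, so maple finishes higher.

    substrate + free catalyst → catalyst intermediate A (k = 451 M⁻¹ min⁻¹, Ea = 58.0 kJ mol⁻¹)
    catalyst intermediate A → catalyst intermediate B (k = 57.8 min⁻¹, Ea = 68.0 kJ mol⁻¹)
    coupling partner + catalyst intermediate B ⇌ catalyst intermediate C (K = 32.0 M⁻¹, k = 27000 M⁻¹ min⁻¹, Ea = 44.0 kJ mol⁻¹, ΔH = −25.0 kJ mol⁻¹)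
    catalyst intermediate C → free catalyst + target (k = 51.8 min⁻¹, Ea = 73.0 kJ mol⁻¹)
    target ⇌ isomer of the product (K = 0.417, k = 0.0287 min⁻¹, Ea = 110 kJ mol⁻¹, ΔH = 51.0 kJ mol⁻¹)
    target → over-reaction product (k = 3.04 × 10⁻⁵ min⁻¹, Ea = 125 kJ mol⁻¹)
    (constants at 60 °C)

In maple the fraction left is 70.6% against my 49.6%, and at 1500 min it is 70.6%, which equals one over one plus the equilibrium constant of target ⇌ isomer of the product at 60 °C, 70.6%. A repeat of maple at 35 °C takes the same reckoning: I extrapolate g to 2.03 × 10⁻⁴ min⁻¹, and over 150 min I reckon the fraction left at 97.0%. That flask gives 95.1%, with target at 16.4% of the substrate charged and 83% of the substrate still unbound.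

The numbers in the tables were generated by integration for an exercise.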